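Remarks on the chemistry: cembrane numbering is used throughout (C1 carries the isopropyl group, C18 and C19 are the methyls on C4 and C8, C20 is the lactone carbonyl). The carbinol carbon C3 of the eastern fragment is carried as both epimers, because this centre is destroyed in the key step.

## Structural features

- Target 31 is a cembranoid. A 14-membered carbocycle (C1–C14) is bridged between C8 and C12 by O–C20(=O), so that C8–C9–C10–C11=C12–C20–O form a seven-membered α,β-unsaturated ε-lactone.
- The lactone oxygen sits on the quaternary, methyl-bearing C8 (8S), next to the secondary acetoxy carbon C7 (7R). These are the only stereocentres; their oxygens are anti when C6–C7–C8–C9 is drawn zigzag.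
- The ring holds a conjugated diene C1=C2–C3=C4 (isopropyl on C1, methyl on C4). C14 is cis to C3 at C1=C2 and C2 is trans to C5 at C3=C4 (1E,3E). The lactone fixes C20 cis to C10 at C11=C12 (11Z), which makes this olefin trans within the macrocycle.
- Fragile groups: the electron-rich diene (acid, electrophilic oxidants), the ester of a tertiary alcohol, and the secondary acetate beside a tertiary carbinol. An ionising C8 is 1,5-related to the C3=C4 olefin, which invites cation–olefin cyclisation.
- The real difficulty is the 14-membered carbocycle with three trisubstituted olefins of defined geometry, together with the acylated tertiary carbinol C8 next to C7.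
- Feature exploited by the key step: the oxygenated ring carbon C7 and the ring olefin C3=C4 form the array O–C7–C6–C5–C4=C3, the retron of a Claisen rearrangement. Because C3 and C7 are both ring atoms, the retro-Claisen turns the 14-membered carbocycle into a 12-membered oxacycle (ring O between C3 and C7, C6 and C4=C5 exocyclic), that is, into a macrolactone plus one methylene carbon.

## Logic of the disconnections

**31 to 28.** The acyl–oxygen bond C20–O(C8) is cut and C20 is lowered to the primary allylic alcohol. A tertiary ester is hard to make by acylation, but forms readily when a lactol between C20 and the C8 hydroxyl is oxidised. This removes the small ring and leaves C20 as a silyl-protected alcohol that is inert to a titanium carbenoid. The forward step demands that C20 is already cis to C10 and that the C7 hydroxyl is blocked (acetate in 27), so that only the C8 hydroxyl can close.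

**28 to 25 (through 27 and 26).** The C7–H bond is removed: silyl ether, acetate and carbinol go back to the α-hydroxy ketone. The ketone is what the key step delivers, and C8 can control C7 through a chelate. The forward reduction must deliver hydride from the face of the C8 methyl group.

**25 to 22 (through 24 and 23).** The C5–C6 bond is cut and the C3–O bond is restored, with the π-bonds shifting from C3=C4 and C7=O to C4=C5 and C6=C7; C6 is then removed to leave the lactone carbonyl of 22. This trades the macrocarbocycle for a 12-membered lactone, and the forward rearrangement creates the C3=C4 olefin (hence the diene), the C7 carbonyl and the 14-membered ring in one event. The C3 stereocentre of 22 becomes irrelevant. The forward step needs the [3,3] shift to run through the exocyclic isopropenyl group and not through the ring olefin, a chair transition state, and non-ionising conditions.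

**22 to 19 (through 21).** The ester bond C7(=O)–O(C3) is cut to give the seco acid. Macrolactonisation is the most dependable macrocyclic ring closure, and only the secondary C3 hydroxyl can cyclise. The demand is activation of a hindered α-quaternary acid without acylating the tertiary C8 hydroxyl.

**19 to 10 and 16 (through 18).** The sp3–sp2 bond C14–C1 is cut. This divides the chain into two pieces of similar size and transfers the C1=C2 geometry from an alkenyl iodide with retention. The demand is hydroboration of only the terminal vinyl group of 10.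

**16 to 11 and 12 (through 14).** The C1–I and C2–H bonds and then the C2–C3 bond are cut. Hydroxyl-directed trans-hydroalumination and iodinolysis place iodine cis to C3; the alkynol comes from an acetylide and an enal.

**10 to 4 and 8.** The sp3–sp2 bond C10–C11 is cut, with retention at the alkenyl iodide, so that C10 ends cis to C20.

**8 to 5 (through 7).** The C12–C13 and C11–I bonds are cut. Anti-carbomagnesiation of a propargylic alcohol sets the trisubstituted olefin in one step and brings C20 in at the alcohol level.

**4 to 1 (through 3 and 2).** C8 with its methyl, oxygen and carboxyl (C7) comes unchanged from the chiral pool. The acetonide masks acid and tertiary alcohol together.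

In one sentence: Claisen ring expansion of the 12-membered 2-methylidene allyl vinyl ether 23, made from macrolactone 22 with a titanium methylidene, to the 14-membered dienone 24.

## Other disconnections considered

**Alternative 1:** (the first that comes to mind) Cut C2–C3 of the diene. The forward key step is an intramolecular Stille coupling of the iodo-stannane A1, which already carries the ε-lactone and the acetate.
- It needs two stereodefined trisubstituted alkenyl-metal and alkenyl-halide termini at the ends of a long linear chain.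
- The tertiary lactone must be made early and carried through organometallic steps.
- The ring is closed by an entropically costly coupling of two hindered partners, which adds no stereochemical information.
- The chosen plan closes the large ring as an ester and lets a sigmatropic shift build the diene.

**Alternative 2:** (biomimetic) Cut the alkyl–oxygen bond C8–O of the lactone. The forward key step is acid-promoted transannular opening of epoxy acid A2 at C8 by the C20 carboxyl with inversion.
- A2 must come from the tetraenoic acid A3, which itself requires a conventional carbocyclic macrocyclisation.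
- One of four olefins of A3 would have to be epoxidised enantioselectively without a directing group.
- In A2 the epoxide is 1,5-related to the C3=C4 olefin, the classical arrangement for cation–olefin cyclisation, and attack at the less hindered C7 would give the eight-membered lactone.
- The chosen plan sets C8 from the chiral pool and C7 by chelation.

**Alternative 3:** Cut C2–C3 together with the C1–C4 link. The forward key step is thermal conrotatory opening of the cis-fused cyclobutene A4 (bicyclo[10.2.0]), a two-carbon ring expansion that would give the ring-cis/ring-trans diene.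
- A4 contains two adjacent quaternary carbons and still needs a 12-membered carbocycle, so nothing is gained in simplicity.
- Of the two conrotatory modes, only isopropyl-outward/methyl-inward gives the target, and nothing in A4 secures this.
- The chosen ring expansion starts from a 12-membered lactone that is closed by esterification.

Key step: step 13

## Route

Step 1
Reactants: 1 (S)-citramalic acid
Product: 2 2-[(4S)-2,2,4-trimethyl-5-oxo-1,3-dioxolan-4-yl]acetic acid
Conditions: 2,2-dimethoxypropane, TsOH·H2O (cat.), CH2Cl2, rt
Reagents that add atoms: 2,2-dimethoxypropane COC(C)(C)OC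
Why: Acetalisation of the α-hydroxy acid; the five-membered dioxolanone should form in preference to the six-membered dioxanone of the β-carboxyl, as with malic acid, and the stereocentre is not touched.

Step 2
Reactants: 2 2-[(4S)-2,2,4-trimethyl-5-oxo-1,3-dioxolan-4-yl]acetic acid
Product: 3 (5S)-5-(2-hydroxyethyl)-2,2,5-trimethyl-1,3-dioxolan-4-one
Conditions: BH3·SMe2, THF, 0 °C to rt; MeOH quench, neutral work-up
Reagents that add atoms: none
Why: Borane reduces the free carboxylic acid chemoselectively beside the dioxolanone ester; neutral, cold handling should avoid translactonisation to the butyrolactone.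

Step 3
Reactants: 3 (5S)-5-(2-hydroxyethyl)-2,2,5-trimethyl-1,3-dioxolan-4-one
Product: 4 (5S)-5-(2-iodoethyl)-2,2,5-trimethyl-1,3-dioxolan-4-one
Conditions: I2, PPh3, imidazole, CH2Cl2, 0 °C
Reagents that add atoms: iodine II
Why: Appel-type iodination, SN2 at a primary carbon under buffered conditions.

Step 4
Reactants: 5 prop-2-yn-1-ol
Product: 7 (2Z)-2-(iodomethylidene)but-3-en-1-ol, via alkenylmagnesium chelate 6 (not isolated)
Conditions: vinylMgBr (3 equiv), CuI (10 mol%), THF, −20 °C to rt; then I2, −78 to 0 °C
Reagents that add atoms: vinylmagnesium bromide C=C[Mg]Br; iodine II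
Why: Copper-catalysed anti-carbomagnesiation of a propargylic alcohol (Duboudin): vinyl adds to the proximal alkyne carbon and magnesium to the terminal carbon within a five-membered chelate; iodinolysis with retention puts iodine cis to CH2OH, which fixes C20 cis to the later C10.

Step 5
Reactants: 7 (2Z)-2-(iodomethylidene)but-3-en-1-ol
Product: 8 tert-butyl{[(2Z)-2-(iodomethylidene)but-3-en-1-yl]oxy}diphenylsilane
Conditions: TBDPSCl, imidazole, CH2Cl2, 0 °C to rt
Reagents that add atoms: tert-butyl(chloro)diphenylsilane CC(C)(C)[Si](Cl)(c1ccccc1)c1ccccc1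
Why: Standard silylation; the TBDPS ether should survive palladium, borane, the titanium carbenoid and heating, and is removed by fluoride near the end.

Step 6
Reactants: 4 (5S)-5-(2-iodoethyl)-2,2,5-trimethyl-1,3-dioxolan-4-one; 8 tert-butyl{[(2Z)-2-(iodomethylidene)but-3-en-1-yl]oxy}diphenylsilane
Product: 10 (5S)-5-[(3Z)-4-({[tert-butyl(diphenyl)silyl]oxy}methyl)hexa-3,5-dien-1-yl]-2,2,5-trimethyl-1,3-dioxolan-4-one, via alkylzinc iodide 9 (not isolated)
Conditions: Zn dust (activated), LiCl, THF, 35 °C; then 8, Pd2(dba)3 (2.5 mol%), SPhos (10 mol%), THF, rt to 40 °C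
Reagents that add atoms: none
Why: Zinc insertion tolerates the dioxolanone; Negishi sp3–sp2 coupling proceeds with retention at the alkenyl iodide, so C10 takes the place of iodine cis to C20.

Step 7
Reactants: 11 3-methylbut-1-yne; 12 2-methylprop-2-enal (methacrolein)
Product: 14 (3RS)-2,6-dimethylhept-1-en-4-yn-3-ol, via lithium acetylide 13 (not isolated)
Conditions: n-BuLi, THF, −78 °C; then 12, −78 to 0 °C; NH4Cl (aq)
Reagents that add atoms: none
Why: 1,2-Addition of a lithium acetylide to an enal; C3 is made racemic on purpose because it is destroyed in step 13.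

Step 8
Reactants: 14 (3RS)-2,6-dimethylhept-1-en-4-yn-3-ol
Product: 16 (3RS,4Z)-5-iodo-2,6-dimethylhepta-1,4-dien-3-ol, via alkenylaluminate 15 (not isolated)
Conditions: Red-Al, THF, 0 °C to rt; then I2, THF, −78 °C
Reagents that add atoms: iodine II
Why: Alkoxide-directed trans-hydroalumination of the propargylic alcohol places aluminium on the distal carbon in a five-membered ring; iodinolysis with retention should give the (Z)-γ-iodo allylic alcohol, with iodine (later C14) cis to C3 and isopropyl trans.

Step 9
Reactants: 10 (5S)-5-[(3Z)-4-({[tert-butyl(diphenyl)silyl]oxy}methyl)hexa-3,5-dien-1-yl]-2,2,5-trimethyl-1,3-dioxolan-4-one; 16 (3RS,4Z)-5-iodo-2,6-dimethylhepta-1,4-dien-3-ol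
Product: 18 (5S)-5-[(3Z,7E,9RS)-4-({[tert-butyl(diphenyl)silyl]oxy}methyl)-9-hydroxy-10-methyl-7-(propan-2-yl)undeca-3,7,10-trien-1-yl]-2,2,5-trimethyl-1,3-dioxolan-4-one, via B-alkyl-9-BBN 17 (not isolated)
Conditions: 9-BBN, THF, 0 °C to rt; then 16, PdCl2(dppf) (5 mol%), AsPh3, Cs2CO3, DMF/THF/H2O, rt
Reagents that add atoms: none
Why: 9-BBN should add only to the terminal monosubstituted vinyl group at C14 (the trisubstituted olefin is far slower); B-alkyl Suzuki–Miyaura coupling with retention at C1 sets C14 cis to C3, and any hydrolysis of the dioxolanone by the base only anticipates step 10.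

Step 10
Reactants: 18 the dioxolanone trienol of step 9
Product: 19 (2S,5Z,9E,11RS)-6-({[tert-butyl(diphenyl)silyl]oxy}methyl)-2,11-dihydroxy-2,12-dimethyl-9-(propan-2-yl)trideca-5,9,12-trienoic acid
Conditions: LiOH·H2O, THF/H2O, 0 °C to rt; 0.5 M HCl to pH 4 at 0 °C
Reagents that add atoms: lithium hydroxide [Li+].[OH-]
Why: Saponification of the activated dioxolanone frees the C7 acid and the tertiary C8 hydroxyl together with loss of acetone; cold, brief acidification should spare the bis-allylic alcohol.

Step 11
Reactants: 19 the seco acid of step 10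
Product: 21 (3S,6Z,10E,12RS)-7-({[tert-butyl(diphenyl)silyl]oxy}methyl)-3-hydroxy-3-methyl-10-(propan-2-yl)-12-(prop-1-en-2-yl)-1-oxacyclododeca-6,10-dien-2-one, via mixed anhydride 20 (not isolated)
Conditions: 2-methyl-6-nitrobenzoic anhydride (1.5 equiv), DMAP (6 equiv), toluene, 1 mM, rt to 40 °C, slow addition of 19
Reagents that add atoms: none
Why: Shiina macrolactonisation; only the secondary C3 hydroxyl can close a ring (12-membered), the tertiary α-hydroxyl is too hindered to be acylated, and the cis arrangement of C14 and C3 at C1=C2 brings the chain ends together.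

Step 12
Reactants: 21 the 12-membered hydroxy lactone
Product: 22 the 3-O-trimethylsilyl ether of 21 (C8–OTMS in cembrane numbering)
Conditions: TMSOTf, 2,6-lutidine, CH2Cl2, −78 °C
Reagents that add atoms: trimethylsilyl triflate C[Si](C)(C)OS(=O)(=O)C(F)(F)F
Why: Silylation of the tertiary alcohol prevents titanium alkoxide formation and an α-ketol shift during heating in step 13; the tertiary TMS ether can later be cleaved selectively beside TBDPS.

Step 13
Reactants: 22 the 12-membered silyloxy lactone
Product: 24 (2S,5Z,9E,11E)-6-({[tert-butyl(diphenyl)silyl]oxy}methyl)-2,12-dimethyl-9-(propan-2-yl)-2-[(trimethylsilyl)oxy]cyclotetradeca-5,9,11-trien-1-one, via enol ether 23 (not isolated)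
Conditions: Cp2TiMe2 (3 equiv), toluene, 75 °C, dark, 16 h; then dilute to 5 mM, Et3N (1%), 130 °C (sealed), 8 h
Reagents that add atoms: dimethyltitanocene C[Ti](C)(C1C=CC=C1)C1C=CC=C1
Why: Dimethyltitanocene loses methane to give Cp2Ti=CH2, which converts the lactone carbonyl C7=O into the exocyclic enol ether C7=C6H2 by [2+2]/retro-[2+2] (Petasis methylenation, well established for hindered α-oxygenated lactones); the resulting allyl vinyl ether C6=C7–O–C3–C4=C5 then undergoes a concerted suprafacial [3,3] shift. The closest known reaction type is the Claisen ring expansion of 2-methylidene-6-vinyltetrahydropyrans to cyclooctenones and tandem titanium methylenation–Claisen sequences. The 14-membered carbocycle is closed by ring expansion: the C5–C6 bond forms between the two exocyclic termini while the ring C3–O bond breaks, so the 12-membered oxacycle becomes the carbocycle with the oxygen expelled into the C7 carbonyl. No stereocentre is created: C3 is destroyed (both epimers converge) and C8 is a spectator. The new C3=C4 olefin should be E because a chair transition state places the ring carbon C2 pseudo-equatorial on C3, away from the quaternary C8 substituent on C7; this completes the 1E,3E-diene, whose C1=C2 geometry was fixed in steps 8 and 9. The selectivity needed is rearrangement through the isopropenyl group and not through the ring olefin C1=C2; bonding to the unsubstituted CH2 terminus C5 is favoured over bonding to the fully substituted, isopropyl-bearing C1, which would create a quaternary centre in a strained ten-membered ring. C=O formation and diene conjugation drive the step, and the Cope rearrangement of the C11=C12/C1=C2 1,5-diene should need a clearly higher temperature.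

Step 14
Reactants: 24 the 14-membered silyloxy ketone
Product: 25 (2S,5Z,9E,11E)-6-({[tert-butyl(diphenyl)silyl]oxy}methyl)-2-hydroxy-2,12-dimethyl-9-(propan-2-yl)cyclotetradeca-5,9,11-trien-1-one
Conditions: PPTS (cat.), MeOH, 0 °C to rt
Reagents that add atoms: none
Why: Mild acidic methanolysis cleaves the tertiary TMS ether; the primary TBDPS ether and the diene should be untouched.

Step 15
Reactants: 25 the α-hydroxy ketone
Product: 26 (1R,2S,5Z,9E,11E)-6-({[tert-butyl(diphenyl)silyl]oxy}methyl)-2,12-dimethyl-9-(propan-2-yl)cyclotetradeca-5,9,11-triene-1,2-diol (7R,8S in cembrane numbering)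
Conditions: Zn(BH4)2, Et2O, −30 to 0 °C; NH4Cl (aq)
Reagents that add atoms: none
Why: Cram-chelate controlled reduction: Zn(II) bridges the C7 carbonyl and the C8 hydroxyl, and hydride enters from the face of the smaller C8 substituent (CH3 rather than the ring CH2-9), which should give 7R with the two oxygens anti.

Step 16
Reactants: 26 the 7,8-diol
Product: 27 the C7 monoacetate of 26, (1R,2S,5Z,9E,11E)-6-({[tert-butyl(diphenyl)silyl]oxy}methyl)-2-hydroxy-2,12-dimethyl-9-(propan-2-yl)cyclotetradeca-5,9,11-trien-1-yl acetate
Conditions: Ac2O, pyridine, DMAP (cat.), CH2Cl2, 0 °C to rt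
Reagents that add atoms: acetic anhydride CC(=O)OC(C)=O
Why: The secondary alcohol is acetylated while the tertiary C8 hydroxyl stays free under these conditions; this also blocks C7–OH from the later ring closure.

Step 17
Reactants: 27 the silyl ether acetate
Product: 28 (1R,2S,5Z,9E,11E)-2-hydroxy-6-(hydroxymethyl)-2,12-dimethyl-9-(propan-2-yl)cyclotetradeca-5,9,11-trien-1-yl acetate
Conditions: TBAF, AcOH (1:1), THF, 0 °C to rt
Reagents that add atoms: none
Why: Fluoride desilylation, buffered with acetic acid so that the acetate neither migrates nor is lost.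

Step 18
Reactants: 28 the hydroxy allylic alcohol
Product: 31 CNP0291129.1, via hydroxy enal 29 (not isolated), via lactol 30 (not isolated)
Conditions: TEMPO (0.2 equiv), PhI(OAc)2 (3 equiv), CH2Cl2, rt
Reagents that add atoms: none
Why: Oxidative lactonisation of a diol: the primary allylic alcohol is oxidised to the (Z)-enal, the C8 hydroxyl adds to give the seven-membered lactol, and this is oxidised to the lactone; the tertiary ester thus forms without acylating a tertiary alcohol, and the acetate on C7 excludes the eight-membered isomer.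

## Compound list

1 | (S)-citramalic acid | OC(=O)C[C@](C)(O)C(=O)O | starting material
2 | 2-[(4S)-2,2,4-trimethyl-5-oxo-1,3-dioxolan-4-yl]acetic acid | OC(=O)C[C@]1(C)OC(C)(C)OC1=O | intermediate
3 | (5S)-5-(2-hydroxyethyl)-2,2,5-trimethyl-1,3-dioxolan-4-one | OCC[C@]1(C)OC(C)(C)OC1=O | intermediate
4 | (5S)-5-(2-iodoethyl)-2,2,5-trimethyl-1,3-dioxolan-4-one | ICC[C@]1(C)OC(C)(C)OC1=O | intermediate
5 | prop-2-yn-1-ol | C#CCO | starting material
6 | cyclic alkenylmagnesium alkoxide from anti-carbomagnesiation (Mg cis to CH2O) | C=CC1=C[Mg]OC1 | intermediate (not isolated)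
7 | (2Z)-2-(iodomethylidene)but-3-en-1-ol | OC/C(C=C)=C\I | intermediate
8 | tert-butyl{[(2Z)-2-(iodomethylidene)but-3-en-1-yl]oxy}diphenylsilane | CC(C)(C)[Si](c1ccccc1)(c1ccccc1)OC/C(C=C)=C\I | intermediate
9 | {2-[(4S)-2,2,4-trimethyl-5-oxo-1,3-dioxolan-4-yl]ethyl}zinc iodide | I[Zn]CC[C@]1(C)OC(C)(C)OC1=O | intermediate (not isolated)
10 | (5S)-5-[(3Z)-4-({[tert-butyl(diphenyl)silyl]oxy}methyl)hexa-3,5-dien-1-yl]-2,2,5-trimethyl-1,3-dioxolan-4-one | C=C/C(CO[Si](c1ccccc1)(c1ccccc1)C(C)(C)C)=C/CC[C@]1(C)OC(C)(C)OC1=O | intermediate
11 | 3-methylbut-1-yne | CC(C)C#C | starting material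
12 | 2-methylprop-2-enal | CC(=C)C=O | starting material
13 | lithium 3-methylbut-1-yn-1-ide | CC(C)C#C[Li] | intermediate (not isolated)
14 | (3RS)-2,6-dimethylhept-1-en-4-yn-3-ol | CC(C)C#CC(O)C(C)=C | intermediate
15 | sodium oxa-aluminacyclopentene from trans-hydroalumination of 14 (Al on the isopropyl-bearing carbon) | CC(C)C1=CC(C(C)=C)O[Al-]1(OCCOC)OCCOC.[Na+] | intermediate (not isolated)
16 | (3RS,4Z)-5-iodo-2,6-dimethylhepta-1,4-dien-3-ol | CC(C)/C(I)=C/C(O)C(C)=C | intermediate
17 | B-alkyl-9-BBN from hydroboration of 10 at C14 | CC(C)(C)[Si](c1ccccc1)(c1ccccc1)OC/C(CCB1C2CCCC1CCC2)=C\CC[C@]1(C)OC(C)(C)OC1=O | intermediate (not isolated)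
18 | (5S)-5-[(3Z,7E,9RS)-4-({[tert-butyl(diphenyl)silyl]oxy}methyl)-9-hydroxy-10-methyl-7-(propan-2-yl)undeca-3,7,10-trien-1-yl]-2,2,5-trimethyl-1,3-dioxolan-4-one | C=C(C)C(O)/C=C(/C(C)C)CC/C(CO[Si](c1ccccc1)(c1ccccc1)C(C)(C)C)=C/CC[C@]1(C)OC(C)(C)OC1=O | intermediate
19 | (2S,5Z,9E,11RS)-6-({[tert-butyl(diphenyl)silyl]oxy}methyl)-2,11-dihydroxy-2,12-dimethyl-9-(propan-2-yl)trideca-5,9,12-trienoic acid | C=C(C)C(O)/C=C(/C(C)C)CC/C(CO[Si](c1ccccc1)(c1ccccc1)C(C)(C)C)=C/CC[C@](C)(O)C(=O)O | intermediate
20 | mixed anhydride of 19 with 2-methyl-6-nitrobenzoic acid | C=C(C)C(O)/C=C(/C(C)C)CC/C(CO[Si](c1ccccc1)(c1ccccc1)C(C)(C)C)=C/CC[C@](C)(O)C(=O)OC(=O)c1c(C)cccc1[N+](=O)[O-] | intermediate (not isolated)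
21 | (3S,6Z,10E,12RS)-7-({[tert-butyl(diphenyl)silyl]oxy}methyl)-3-hydroxy-3-methyl-10-(propan-2-yl)-12-(prop-1-en-2-yl)-1-oxacyclododeca-6,10-dien-2-one | C=C(C)C1/C=C(/C(C)C)CC/C(CO[Si](c2ccccc2)(c2ccccc2)C(C)(C)C)=C/CC[C@](C)(O)C(=O)O1 | intermediate
22 | 3-O-trimethylsilyl ether of 21 | C=C(C)C1/C=C(/C(C)C)CC/C(CO[Si](c2ccccc2)(c2ccccc2)C(C)(C)C)=C/CC[C@](C)(O[Si](C)(C)C)C(=O)O1 | intermediate
23 | (3S,6Z,10E,12RS)-7-({[tert-butyl(diphenyl)silyl]oxy}methyl)-3-methyl-2-methylidene-10-(propan-2-yl)-12-(prop-1-en-2-yl)-3-[(trimethylsilyl)oxy]-1-oxacyclododeca-6,10-diene | C=C(C)C1/C=C(/C(C)C)CC/C(CO[Si](c2ccccc2)(c2ccccc2)C(C)(C)C)=C/CC[C@](C)(O[Si](C)(C)C)C(=C)O1 | intermediate (not isolated)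
24 | (2S,5Z,9E,11E)-6-({[tert-butyl(diphenyl)silyl]oxy}methyl)-2,12-dimethyl-9-(propan-2-yl)-2-[(trimethylsilyl)oxy]cyclotetradeca-5,9,11-trien-1-one | O=C1CC/C(C)=C/C=C(/C(C)C)CC/C(CO[Si](c2ccccc2)(c2ccccc2)C(C)(C)C)=C/CC[C@]1(C)O[Si](C)(C)C | intermediate
25 | (2S,5Z,9E,11E)-6-({[tert-butyl(diphenyl)silyl]oxy}methyl)-2-hydroxy-2,12-dimethyl-9-(propan-2-yl)cyclotetradeca-5,9,11-trien-1-one | O=C1CC/C(C)=C/C=C(/C(C)C)CC/C(CO[Si](c2ccccc2)(c2ccccc2)C(C)(C)C)=C/CC[C@]1(C)O | intermediate
26 | (1R,2S,5Z,9E,11E)-6-({[tert-butyl(diphenyl)silyl]oxy}methyl)-2,12-dimethyl-9-(propan-2-yl)cyclotetradeca-5,9,11-triene-1,2-diol | O[C@@H]1CC/C(C)=C/C=C(/C(C)C)CC/C(CO[Si](c2ccccc2)(c2ccccc2)C(C)(C)C)=C/CC[C@]1(C)O | intermediate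
27 | (1R,2S,5Z,9E,11E)-6-({[tert-butyl(diphenyl)silyl]oxy}methyl)-2-hydroxy-2,12-dimethyl-9-(propan-2-yl)cyclotetradeca-5,9,11-trien-1-yl acetate | CC(=O)O[C@@H]1CC/C(C)=C/C=C(/C(C)C)CC/C(CO[Si](c2ccccc2)(c2ccccc2)C(C)(C)C)=C/CC[C@]1(C)O | intermediate
28 | (1R,2S,5Z,9E,11E)-2-hydroxy-6-(hydroxymethyl)-2,12-dimethyl-9-(propan-2-yl)cyclotetradeca-5,9,11-trien-1-yl acetate | CC(=O)O[C@@H]1CC/C(C)=C/C=C(/C(C)C)CC/C(CO)=C/CC[C@]1(C)O | intermediate
29 | (1R,2S,5Z,9E,11E)-6-formyl-2-hydroxy-2,12-dimethyl-9-(propan-2-yl)cyclotetradeca-5,9,11-trien-1-yl acetate | CC(=O)O[C@@H]1CC/C(C)=C/C=C(/C(C)C)CC/C(C=O)=C/CC[C@]1(C)O | intermediate (not isolated)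
30 | seven-membered lactol between C20 and O–C8 (both anomers) | CC(=O)O[C@@H]1CC/C(C)=C/C=C(/C(C)C)CCC2=CCC[C@]1(C)OC2O | intermediate (not isolated)
31 | CNP0291129.1, (7R,8S,1E,3E,11Z)-7-acetoxycembra-1,3,11-trien-20,8-olide | CC(=O)O[C@@H]1CC/C(C)=C/C=C(/C(C)C)CCC2=CCC[C@]1(C)OC2=O | target

## Step count and least certain steps

Total: 18 steps. Longest linear sequence: 14 steps (1–3, 6, 9–18).

**Step 13 (key step).** The methylenation of the hindered α-quaternary lactone may be slow. The doubly allylic C3–O bond of the enol ether may ionise (titanium residues, trace acid) to a pentadienyl cation and an enolate; this would erode the E-selectivity at C3=C4 and allow recombination at C3 or C1. The enol ether may also hydrolyse.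

Fallback: form the C5–C6 bond by intramolecular enolate alkylation. It sets out from 16 and 17 (made from 10 as in step 9) and comes back at 24.
- Rhenium-catalysed 1,3-hydroxyl transposition of 16 (Ph3SiOReO3, Et2O, −40 to 0 °C) should give the conjugated primary alcohol (2E,4Z)-5-iodo-2,6-dimethylhepta-2,4-dien-1-ol F1.
- B-alkyl Suzuki coupling of F1 with 17 (conditions of step 9) gives the dioxolanone dienol F2.
- Methyllithium (2.2 equiv, THF, −78 °C) opens the dioxolanone with loss of acetone to the α-hydroxy methyl ketone F3.
- CBr4/PPh3 converts the primary allylic alcohol into the allylic bromide F4.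
- TMSOTf/2,6-lutidine gives the tertiary silyl ether F5.
- KHMDS (THF, −78 to 0 °C, 1 mM) forms the only possible enolate (at C6), which should close the 14-membered ring by SN2 at C5 to give 24.

**Step 11.** Acyl transfer from the mixed anhydride may be misdirected to the aryl carbonyl, because the aliphatic carboxyl is α-quaternary; this would aroylate C3–OH or favour dimers.

Fallback: ring closure without carboxyl activation. It sets out from 18 and comes back at 21. NaHMDS (THF, 0 °C to rt, 1 mM) generates the C3 alkoxide, which opens the dioxolanone (an activated acylal ester) by intramolecular transesterification with loss of acetone. No new compound is made.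

**Step 15.** Facial selectivity may be poor if peripheral attack on the macrocyclic ketone overrides the zinc chelate. An α-ketol shift of 25 under Lewis-acidic conditions is a second risk.

Fallback: reagent control on the silyl ether. It sets out from 24 and comes back at 26. (S)-2-Methyl-CBS-oxazaborolidine with catecholborane (toluene, −78 °C), with the quaternary C8 as the large group, should give the (7R)-alcohol F6; PPTS/MeOH then removes the TMS group to give 26.

**Step 18.** Ring closure to the seven-membered lactol by a tertiary hydroxyl may be unfavourable. The oxidation would then stall at the enal, which can isomerise about C11=C12.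

Fallback: acylation in place of lactol oxidation. It sets out from 28 and comes back at 31. MnO2 (CH2Cl2) gives enal 29, now isolated; Pinnick oxidation (NaClO2, NaH2PO4, 2-methylbut-2-ene, t-BuOH/H2O) gives the hydroxy acid F7; Yamaguchi lactonisation (2,4,6-trichlorobenzoyl chloride, Et3N, then DMAP, toluene, 60 °C) closes the ε-lactone on the tertiary alcohol to give 31.

## Further compounds

F1 | step 13 | (2E,4Z)-5-iodo-2,6-dimethylhepta-2,4-dien-1-ol | CC(C)/C(I)=C/C=C(\C)CO
F2 | step 13 | (5S)-5-[(3Z,7E,9E)-4-({[tert-butyl(diphenyl)silyl]oxy}methyl)-11-hydroxy-10-methyl-7-(propan-2-yl)undeca-3,7,9-trien-1-yl]-2,2,5-trimethyl-1,3-dioxolan-4-one | OC/C(C)=C/C=C(/C(C)C)CC/C(CO[Si](c1ccccc1)(c1ccccc1)C(C)(C)C)=C/CC[C@]1(C)OC(C)(C)OC1=O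
F3 | step 13 | (3S,6Z,10E,12E)-7-({[tert-butyl(diphenyl)silyl]oxy}methyl)-3,14-dihydroxy-3,13-dimethyl-10-(propan-2-yl)tetradeca-6,10,12-trien-2-one | OC/C(C)=C/C=C(/C(C)C)CC/C(CO[Si](c1ccccc1)(c1ccccc1)C(C)(C)C)=C/CC[C@](C)(O)C(C)=O
F4 | step 13 | (3S,6Z,10E,12E)-14-bromo-7-({[tert-butyl(diphenyl)silyl]oxy}methyl)-3-hydroxy-3,13-dimethyl-10-(propan-2-yl)tetradeca-6,10,12-trien-2-one | BrC/C(C)=C/C=C(/C(C)C)CC/C(CO[Si](c1ccccc1)(c1ccccc1)C(C)(C)C)=C/CC[C@](C)(O)C(C)=O
F5 | step 13 | 3-O-trimethylsilyl ether of F4 | BrC/C(C)=C/C=C(/C(C)C)CC/C(CO[Si](c1ccccc1)(c1ccccc1)C(C)(C)C)=C/CC[C@](C)(O[Si](C)(C)C)C(C)=O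
F0 | step 11 | none | none
F6 | step 15 | (1R,2S,5Z,9E,11E)-6-({[tert-butyl(diphenyl)silyl]oxy}methyl)-2,12-dimethyl-9-(propan-2-yl)-2-[(trimethylsilyl)oxy]cyclotetradeca-5,9,11-trien-1-ol | O[C@@H]1CC/C(C)=C/C=C(/C(C)C)CC/C(CO[Si](c2ccccc2)(c2ccccc2)C(C)(C)C)=C/CC[C@]1(C)O[Si](C)(C)C
F7 | step 18 | (1Z,5E,7E,11R,12S)-11-acetoxy-12-hydroxy-8,12-dimethyl-5-(propan-2-yl)cyclotetradeca-1,5,7-triene-1-carboxylic acid | CC(=O)O[C@@H]1CC/C(C)=C/C=C(/C(C)C)CC/C(C(=O)O)=C/CC[C@]1(C)O
A1 | alternative 1 | seco iodo-stannane carrying the ε-lactone and the acetate (C3 alkenyl iodide, C2 alkenyl tributylstannane) | CC(=O)O[C@H](CC/C(C)=C/I)[C@]1(C)CCC=C(CC/C(=C\[Sn](CCCC)(CCCC)CCCC)C(C)C)C(=O)O1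
A2 | alternative 2 | (7R,8R)-7,8-epoxycembra-1E,3E,11Z-trien-20-oic acid | O1[C@@H]2CC/C(C)=C/C=C(/C(C)C)CC/C(C(=O)O)=C/CC[C@@]12C
A3 | alternative 2 | cembra-1E,3E,7E,11Z-tetraen-20-oic acid | OC(=O)/C1=C\CC/C(C)=C/CC/C(C)=C/C=C(/C(C)C)CC1
A4 | alternative 3 | cis-fused cyclobutene (C1–C4 bond, C2=C3) analogue of the target, bicyclo[10.2.0] core with angular isopropyl and methyl | CC(=O)O[C@@H]1CC[C@]2(C)C=C[C@]2(C(C)C)CCC3=CCC[C@]1(C)OC3=O
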